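**Assumptions:**
- The target SMILES is (2S) by CIP (O > aryl > C3 > H), and I assume the (S)-axial catalyst 15 delivers (2S). If the screen gives (2R), the (R)-catalyst is used instead.
- Catalyst 15 is taken as commercially available, or made in one step from the (S)-TRIP phosphoric acid.

## Retrosynthetic overview
1. Glabrol comes from a bis-MOM flavanone by MOM removal. No new stereocentre is made at this stage.
2. The only ring formed late is the C ring (O1–C2 bond). It is made by an enantioselective 6-endo oxa-Michael cyclisation of a 2'-hydroxychalcone, which sets C2 (proposed new step).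
3. The chalcone comes from a Claisen–Schmidt condensation of two ortho-prenylated phenolic carbonyl fragments. The A and B aromatic rings already exist and are not formed in the route.
4. Each ortho-prenyl phenol is made by O-allylation, aromatic Claisen rearrangement, MOM protection and cross-metathesis with 2-methyl-2-butene.

## Route

**Step 1**
Reactants: 1 (2',4'-dihydroxyacetophenone), 2 (allyl bromide)
Product: 3 (4'-allyloxy-2'-hydroxyacetophenone)
Conditions: K2CO3, acetone, reflux, 6 h
Reagents that add atoms: allyl bromide, C=CCBr
Why: Williamson etherification is selective for the 4'-OH because the 2'-OH is locked in a hydrogen bond to the ketone.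

**Step 2**
Reactants: 3
Product: 4 (1-(3-allyl-2,4-dihydroxyphenyl)ethan-1-one)
Conditions: PhNEt2, 210 °C (microwave), 2 h
Reagents that add atoms: none
Why: the aromatic Claisen [3,3] rearrangement sends allyl mainly to C3', between the two oxygens. The minor C5' isomer is removed by chromatography.

**Step 3**
Reactants: 4, 5 (chloromethyl methyl ether)
Product: 6 (1-[3-allyl-2-hydroxy-4-(methoxymethoxy)phenyl]ethan-1-one)
Conditions: MOMCl, i-Pr2NEt, CH2Cl2, 0 °C, 2 h
Reagents that add atoms: MOMCl, ClCOC
Why: O-alkylation is selective for the free 4'-OH because the chelated 2'-OH is unreactive. The MOM ether is stable to the later base and to the mild acid catalysis.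

**Step 4**
Reactants: 6, 7 (2-methyl-2-butene)
Product: 8 (1-[2-hydroxy-4-(methoxymethoxy)-3-(3-methylbut-2-en-1-yl)phenyl]ethan-1-one)
Conditions: Hoveyda–Grubbs II (5 mol%), 1,4-benzoquinone (10 mol%), 2-methyl-2-butene (20 equiv), CH2Cl2, 40 °C, sealed tube, 16 h
Reagents that add atoms: 2-methyl-2-butene, CC=C(C)C
Why: olefin cross-metathesis converts the terminal allyl into prenyl and releases propene, and benzoquinone suppresses Ru–H isomerisation of allyl to propenyl.

**Step 5**
Reactants: 9 (4-hydroxybenzaldehyde), 2
Product: 10 (4-allyloxybenzaldehyde)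
Conditions: K2CO3, acetone, reflux, 5 h
Reagents that add atoms: allyl bromide, C=CCBr
Why: this is a Williamson O-allylation of the only phenol.

**Step 6**
Reactants: 10
Product: 11 (3-allyl-4-hydroxybenzaldehyde)
Conditions: PhNEt2, 200 °C, 3 h
Reagents that add atoms: none
Why: the aromatic Claisen rearrangement has two equivalent ortho positions, so there is no regiochemical problem.

**Step 7**
Reactants: 11, 5
Product: 12 (3-allyl-4-(methoxymethoxy)benzaldehyde)
Conditions: MOMCl, i-Pr2NEt, CH2Cl2, 0 °C to rt, 3 h
Reagents that add atoms: MOMCl, ClCOC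
Why: this is a standard phenol MOM protection.

**Step 8**
Reactants: 12, 7
Product: 13 (4-(methoxymethoxy)-3-(3-methylbut-2-en-1-yl)benzaldehyde)
Conditions: Hoveyda–Grubbs II (5 mol%), 1,4-benzoquinone (10 mol%), 2-methyl-2-butene (20 equiv), CH2Cl2, 40 °C, sealed tube, 16 h
Reagents that add atoms: 2-methyl-2-butene, CC=C(C)C
Why: this is the same cross-metathesis as step 4, and the aryl aldehyde is inert to it.

**Step 9**
Reactants: 8, 13
Product: 14 ((E)-1-[2-hydroxy-4-(MOMO)-3-prenylphenyl]-3-[4-(MOMO)-3-prenylphenyl]prop-2-en-1-one)
Conditions: 50% aq. KOH (5 equiv), EtOH, 0 °C to rt, 24 h; quench with AcOH at 0 °C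
Reagents that add atoms: none
Why: this is a Claisen–Schmidt aldol condensation. The phenoxide keeps the ortho-hydroxychalcone open, and the cold acidic quench avoids cyclisation to racemic flavanone.

**Step 10**
Reactants: 14, 15 ((S)-TRIP N-triflylphosphoramide catalyst)
Product: 16 ((2S)-7-(methoxymethoxy)-2-[4-(methoxymethoxy)-3-prenylphenyl]-8-prenylchroman-4-one)
Conditions: 15 (10 mol%), toluene (0.01 M), 4 Å MS, 0 °C, 96 h
Reagents that add atoms: none (15 is a catalyst and is not incorporated)
Why: Proposed new method: the confined chiral N-triflyl phosphoramide acts as a bifunctional Brønsted acid, with its N–H activating the enone carbonyl while the P=O accepts the 2'-OH proton as the phenol rotates out of its chelate and adds 6-endo to the β-carbon. The 3,3'-aryl walls discriminate the enone faces, so O1–C2 bond formation sets the (2S) centre, and proton return to C3 gives the ketone without touching C2. It is moderately acidic, so the prenyl alkenes are not protonated at 0 °C, and non-enolate acid conditions largely close the retro-oxa-Michael/racemisation channel that erodes ee with basic amine or thiourea catalysts. The closest known reactions are Brønsted-acid (phosphoric acid) intramolecular oxa-Michael cyclisations and amine/thiourea-catalysed flavanone formation from 2'-hydroxychalcones. What is new is using a strong chiral N-triflyl phosphoramide under kinetic control on a push–pull-deactivated, 4,4'-dialkoxy, bis-prenylated chalcone.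

**Step 11**
Reactants: 16
Product: 17 (glabrol, (2S)-7-hydroxy-2-[4-hydroxy-3-prenylphenyl]-8-prenylchroman-4-one)
Conditions: ZnBr2 (6 equiv), n-PrSH (12 equiv), CH2Cl2, 0 °C, 30 min
Reagents that add atoms: none
Why: mild Lewis-acid/thiol cleavage of both aryl MOM ethers leaves the prenyl alkenes and the C2 centre intact, since the short reaction at 0 °C avoids base and the protic acid heating that would ring-open or racemise the flavanone.

## Compound list
1 | 2',4'-dihydroxyacetophenone | CC(=O)c1ccc(O)cc1O | starting material
2 | allyl bromide | C=CCBr | starting material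
3 | 4'-allyloxy-2'-hydroxyacetophenone | CC(=O)c1ccc(OCC=C)cc1O | intermediate
4 | 1-(3-allyl-2,4-dihydroxyphenyl)ethanone | CC(=O)c1ccc(O)c(CC=C)c1O | intermediate
5 | chloromethyl methyl ether (MOMCl) | ClCOC | starting material
6 | 1-[3-allyl-2-hydroxy-4-(methoxymethoxy)phenyl]ethanone | CC(=O)c1ccc(OCOC)c(CC=C)c1O | intermediate
7 | 2-methyl-2-butene | CC=C(C)C | starting material
8 | 1-[2-hydroxy-4-(methoxymethoxy)-3-prenylphenyl]ethanone | CC(=O)c1ccc(OCOC)c(CC=C(C)C)c1O | intermediate
9 | 4-hydroxybenzaldehyde | O=Cc1ccc(O)cc1 | starting material
10 | 4-allyloxybenzaldehyde | C=CCOc1ccc(C=O)cc1 | intermediate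
11 | 3-allyl-4-hydroxybenzaldehyde | O=Cc1ccc(O)c(CC=C)c1 | intermediate
12 | 3-allyl-4-(methoxymethoxy)benzaldehyde | O=Cc1ccc(OCOC)c(CC=C)c1 | intermediate
13 | 4-(methoxymethoxy)-3-prenylbenzaldehyde | O=Cc1ccc(OCOC)c(CC=C(C)C)c1 | intermediate
14 | (E)-bis-MOM, bis-prenyl 2'-hydroxychalcone | CC(C)=CCc1c(OCOC)ccc(C(=O)/C=C/c2ccc(OCOC)c(CC=C(C)C)c2)c1O | intermediate
15 | (S)-3,3'-bis(2,4,6-triisopropylphenyl)-BINOL N-triflylphosphoramide, the catalyst for step 10 (axial chirality (S) is given in the name, not encoded in the SMILES) | O=P1(NS(=O)(=O)C(F)(F)F)Oc2c(-c3c(C(C)C)cc(C(C)C)cc3C(C)C)cc3ccccc3c2-c2c(O1)c(-c1c(C(C)C)cc(C(C)C)cc1C(C)C)cc1ccccc21 | starting material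
16 | (2S)-bis-MOM-diprenylflavanone | CC(C)=CCc1cc([C@@H]2CC(=O)c3ccc(OCOC)c(CC=C(C)C)c3O2)ccc1OCOC | intermediate
17 | glabrol | CC(C)=CCc1cc([C@@H]2CC(=O)c3ccc(O)c(CC=C(C)C)c3O2)ccc1O | target

## Totals
Total steps: 11. Longest linear sequence: 7 (1 → 3 → 4 → 6 → 8 → 14 → 16 → 17, counting from compound 1; the benzaldehyde branch 9 → 10 → 11 → 12 → 13 → 14 → 16 → 17 is also 7 steps).

## Three steps most likely to fail
1. **Step 10 (proposed new step).** The acid catalyst may be too weak or too slow on the deactivated chalcone, the ee may be modest, or the prenyl groups may be protonated to give chromanes over 96 h.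
   Fallback (known chemistry, changed approach): cyclise 14 to racemic 16 with pyrrolidine in EtOH, resolve by preparative chiral-phase HPLC, and recycle the (R)-enantiomer by DBU-mediated racemisation.
2. **Step 4 (and step 8) cross-metathesis.** It may give low conversion or the propenyl isomer, and Claisen regiochemistry in step 2 feeds the same fragment.
   Fallback: cleave the allyl group (OsO4/NaIO4), then do a Wittig reaction with iPrPPh3I/KOtBu to form the prenyl alkene. For the aryl-aldehyde fragment, do this on the allyl-bearing intermediate before the aldehyde is unmasked.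
3. **Step 11 deprotection.** It could cause partial racemisation or prenyl-to-chromane cyclisation.
   Fallback: drop the MOM groups altogether. Run the aldol on the free-phenol fragments with aq. KOH/EtOH and the enantioselective cyclisation on the free-phenol chalcone, so no deprotection is needed.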